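**The decision.** You asked for a quick number and your hunch was to go by the equilibrium constants. I would reckon from how much X reaches the solution.

L 2.0 × 10⁻⁴ M; Z 0.100 mM; Q 0.022 mM (held); time 30 s

1. the G standing at 30 s, as a percentage of the L charged
2. the change that raises the amount of G at 30 s, in percent of the L charged most ("none" if none brings more than 2 percentage points) (Friday's / Wednesday's / none)
3. amount of G at 30 s, in percent of the L charged, after Wednesday's

    G + X ⇌ Z + J (K1 = 32, k1 = 8500 M⁻¹ s⁻¹)
    L + X ⇌ Z + G (K2 = 64, k2 = 6700 M⁻¹ s⁻¹)
    Q ⇌ X, rate k3*(csat - [X]) (k3 = 0.28 s⁻¹, csat = 0.022 mM)

**The feed.** L takes X and gives G and Z; G takes X and gives J and Z; X comes from Q. Dissolved X has a half-life of 0.52 s against L as charged, forward step alone, and dissolving has a half-time of 2.48 s. Because X goes faster than it comes, the solution stays nearly empty and dissolving is the rate-limiting step. So take the feed, the transfer coefficient times the saturation concentration times the time, as a share of the L charged: 92.4%.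

**The peak.** G is made and eaten by the same X, and the selectivity factor, eating over making, is 1.27. With the way back set aside, the standard result for two such steps in a row puts the peak of G at 32.5% of the L charged, and it costs 85.0% in X. The feed is larger than that cost, so that peak is my number. Either change doubles the feed, to 185%, more than that cost, and with the way back set aside G then stands below the peak, so this reckoning gives no figure of its own for Wednesday's. I keep the peak, 32.5%, as a rough guess for Wednesday's and no more. This reckoning cannot tell the two changes apart.

**The result.** The forecast reads “The feed of X is limited by transfer” and gives 34.3%, 33.5% after Wednesday's, and none as the best change. The flask gives 34.5% and 34.9%, with Friday's best: 2.6 percentage points for it against 0.36 points for Wednesday's.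

**The neighbour.** Each L lost and each J made took up one X, so by 30 s this flask has taken up 69.4% of the L charged, against a feed of 92.4%. The neighbour flask holds 8.0 × 10⁻⁴ M of L, all else the same. Its feed is a quarter of that share, 23.1%, which is less than the cost of the peak, so I read its G as held under the feed. It keeps 81% of its L and makes 2.19% of J, so it has taken up 21.2%, and its G stands at 17.0%.

(The numbers of this flask are invented; no experiment stands behind them.)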